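The amounts come first, so you have the whole problem in front of you:

| flask | left-handed substrate | right-handed substrate | partner | free catalyst | racemization catalyst | remark | time |
|---|---|---|---|---|---|---|---|
| grey | 44 mM | 44 mM | 176 mM | 4.4 mM | 48 µM | the very flask that is asked about, followed so far |  |
| green | 44 mM | 44 mM | 176 mM | 4.4 mM | 24 µM | run made earlier |  |
| flask | 44 mM | 44 mM | 176 mM | 4.4 mM | 48 µM |  | 80 min |

| run | time / min | left-handed product / % | right-handed product / % |
|---|---|---|---|
| grey | 0.500 | 3 | 1 |
| grey | 1.33 | 3 | 3 |
| grey | 3.00 | 11 | 4 |
| grey | 6.00 | 15 | 5 |
| green | 10.0 | 16 | 9 |
| green | 30.0 | 20 | 8 |
| green | 50.0 | 23 | 9 |
| green | 80.0 | 22 | 10 |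

(readings scatter by 1.5 percentage points)

* left-handed product and right-handed product together, in percent of the left-handed substrate and right-handed substrate charged together, at 80 min
* excess of left-handed product over right-handed product in the product at 80 min
* whether the exchange between left-handed substrate and right-handed substrate keeps pace with the reaction: how far the product's excess at 80 min gets from its value without exchange to its value with instant exchange (above 80% keeps pace, below 20% hardly takes part, else lags behind)

- free catalyst is single-handed; left-handed substrate and right-handed substrate are mirror images of each other, charged as a racemate, each of them at the stated concentration
- an excess is the difference of the two amounts in percent of their sum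
- an excess is below zero if the other one leads

Here is my own ledger for the partner, which I take as the limiting reagent, with one partner used per product.

1. Opening balance: the green run holds c(partner) = 176 mM against 88.0 mM of the two substrates together, twice what they could use.

2. Paid into product: the green readings at 50.0 min and 80.0 min average 32.0% of both products together, which books 28.2 mM of partner.

3. Written off: I assume that the other 148 mM of the green run's partner is lost by some side path, although no reading shows this.

4. The chances: follow one substrate molecule while the partner passes it. If each millimole of partner carries off the same fraction of whatever substrate remains, the chances multiply like interest, and the surviving fraction is exp(−reach × c(partner) charged). The reach, the logarithm of the surviving fraction's inverse per unit of partner charged, reads 2.19 L mol⁻¹ from the scattered readings of the green run.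

5. Closing: the grey flask has the same partner and free catalyst, and I keep its doubled racemization catalyst out of these books, so I reckon 32.0% at 80 min.

The forecast gives 33%, an excess of 41%, and exchange that hardly takes part. Where I book lost partner, it says “the catalyst is probably dying or being inhibited”.

The flask gives 30.3% and an excess of 39.2%, and its exchange lags behind, getting 44% of the way.

    partner + free catalyst + left-handed substrate → free catalyst + left-handed product (k = 3.88 L² mol⁻² s⁻¹)
    partner + free catalyst + right-handed substrate → free catalyst + right-handed product (k = 1.56 L² mol⁻² s⁻¹)
    left-handed substrate + racemization catalyst ⇌ right-handed substrate + racemization catalyst, rate k3*[racemization catalyst]*[left-handed substrate] forward; the back reaction follows from the equilibrium constant (k = 24.4 L mol⁻¹ s⁻¹)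
    partner → decomposed reagent (k = 0.00242 s⁻¹)
    2 free catalyst ⇌ resting dimer, settled at all times (K = 230 L mol⁻¹)

In the flask at 80.0 min the partner stands at 0% of its charge, with 26.7 mM of partner in product and 149 mM of decomposed reagent. The green reach, carried to the neighbouring flask with 700 mM of partner, reckons 78.4%, and that flask gives 76.4%.

The runs are calculated on assumed constants, noise included.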